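Ring A is disconnected at C2–C3 and ring B is recognised as (R)-carvone: the carvone ring becomes C5–C10, its methyl C17, its carbonyl C9, and its isopropenyl group C3, C4 and C19. Anti-selective double alkylation at the α′-carbon builds C10 carrying a 2-bromoethyl arm (C1–C2), and the isopropenyl group is oxidised to an acrylate. The key step is a 6-endo-trig radical cyclisation of the C2 radical onto C3 of that acrylate, which closes ring A as a trans-decalin in one operation. It exploits the C19 oxygen on quaternary C4: as an ester it polarises the C3=C4 alkene for endo closure and afterwards directs an equatorial enolate methylation that sets C4.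

Key step: step 5

Remark: labdane numbering (C1–C20) is used for all compounds, including the monocyclic precursors (carvone C1 = C9, C2 = C8, C5 = C5, C6 = C10). 2-Bromoethyl trifluoromethanesulfonate 3 and chloroprene 14 are assumed to be purchasable; 3 can otherwise be made from 2-bromoethanol and Tf2O.

Step 1
Reactants: 1 (R)-(−)-carvone
Product: 2 6-methylcarvone (both C10 epimers)
Conditions: LiN(iPr)2, THF, −78 °C; then MeI, −78 to 0 °C
Reagents that add atoms: iodomethane CI
Why: Kinetic α′-deprotonation of the enone and enolate alkylation; the new centre (future C10) forms as an epimer mixture that the next enolisation erases.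

Step 2
Reactants: 2 6-methylcarvone; 3 2-bromoethyl trifluoromethanesulfonate
Product: 4 bromoethyl ketone (bromoethyl trans to isopropenyl)
Conditions: LiN(iPr)2, THF, −78 °C; then 3, −78 to 0 °C
Reagents that add atoms: none
Why: Enolate alkylation at the triflate terminus (triflate far better leaving group than bromide); the electrophile should enter anti to the adjacent isopropenyl group, so both epimers of 2 converge on one quaternary C10 (methyl cis, C1–C2 arm trans to the C5 substituent).

Step 3
Reactants: 4 bromoethyl ketone
Product: 5 allylic alcohol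
Conditions: SeO2 (cat.), t-BuOOH, salicylic acid (cat.), CH2Cl2, rt
Reagents that add atoms: tert-butyl hydroperoxide CC(C)(C)OO
Why: SeO2 allylic oxidation (ene reaction then [2,3]-shift) should take the methyl of the electron-rich 1,1-disubstituted alkene and leave the electron-poor enone alone; no stereocentre is formed.

Step 4
Reactants: 5 allylic alcohol
Product: 7 bromoethyl acrylate ester, via enal 6 (not isolated)
Conditions: MnO2, 1,4-dimethyl-1,2,4-triazolium iodide (cat.), DBU, MeOH, CH2Cl2, rt
Reagents that add atoms: methanol CO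
Why: Tandem MnO2 allylic oxidation and carbene-catalysed oxidative esterification through the acyl azolium, cyanide-free so the primary bromide survives; no stereocentre is touched.

Step 5
Reactants: 7 bromoethyl acrylate ester
Product: 8 decalin keto ester (C4 epimers)
Conditions: Bu3SnH (syringe pump), AIBN (cat.), benzene (0.01 M), reflux
Reagents that add atoms: none
Why: Bu3Sn• abstracts bromine from 7 and the nucleophilic primary C2 radical adds to C3, the unsubstituted β-carbon of the 2-substituted acrylate, giving the tertiary α-ester radical at C4, which takes hydrogen from Bu3SnH (tin hydride chain; Giese-type intramolecular conjugate addition). Ring A closes in the 6-endo-trig mode, the known preference of 5-hexenyl radicals whose internal alkene carbon carries an ester. The only new stereocentre, C4, arises by unselective hydrogen transfer and is left uncontrolled on purpose because step 7 re-enolises it; the trans ring fusion is already fixed by C5 and C10. The step needs 6-endo over 5-exo closure, cyclisation over direct reduction, and attack on the acrylate rather than on C7 of the enone, which would give a bicyclo[2.2.2]octanone. The ester polarisation and the terminal CH2 should secure the first, slow addition of Bu3SnH at high dilution the second, and the chair-like transition state with both tethers equatorial on ring B the third.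

Step 6
Reactants: 8 decalin keto ester
Product: 9 diene ester (C4 epimers)
Conditions: Zn, CH2Br2, TiCl4, THF/CH2Cl2, 0 °C to rt
Reagents that add atoms: dibromomethane BrCBr
Why: Lombardo methylenation is non-basic, spares the ester and reaches hindered enolisable ketones; it also removes the enone, whose γ-protons would interfere with step 7, and creates no stereocentre.

Step 7
Reactants: 9 diene ester
Product: 10 C4-methylated diene ester
Conditions: LiN(iPr)2, THF, −78 °C; then MeI, DMPU, −78 to 0 °C
Reagents that add atoms: iodomethane CI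
Why: Ester enolate alkylation: both C4 epimers give one enolate, and iodomethane should approach along the equatorial α trajectory away from the axial C10 methyl, so the new methyl is 4α and the ester stays axial (C19, β).

Step 8
Reactants: 10 C4-methylated diene ester
Product: 12 C12 alcohol, via B-alkyl-9-BBN adduct 11 (not isolated)
Conditions: 9-BBN, THF, 0 to 50 °C; then CO (1 atm), KHB(OiPr)3, THF, 0 °C; then KOH, H2O/EtOH; then NaOH, H2O2
Reagents that add atoms: carbon monoxide [C-]#[O+]
Why: Hydroboration–carbonylation–reduction: 9-BBN should add only to the terminal exocyclic alkene and deliver hydrogen to C9 from the α-face opposite the axial C10 methyl (H-9α, chain β), after which CO insertion into the B–C11 bond, hydride reduction of the acylborane and boron-to-oxygen shift on alkaline hydrolysis give the one-carbon-longer primary alcohol.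

Step 9
Reactants: 12 C12 alcohol
Product: 13 C12 iodide
Conditions: PPh3, I2, imidazole, CH2Cl2, 0 °C to rt
Reagents that add atoms: iodine II
Why: Appel-type iodination of an unhindered primary alcohol; no stereocentre is involved.

Step 10
Reactants: 13 C12 iodide; 14 chloroprene
Product: 16 triene ester, via buta-1,3-dien-2-ylmagnesium chloride 15 (not isolated)
Conditions: 14, Mg, ZnCl2 (cat.), THF, reflux; then 13, Li2CuCl4 (cat.), THF, 0 °C
Reagents that add atoms: none
Why: Li2CuCl4-catalysed cross-coupling of a primary alkyl iodide and an alkenyl Grignard reagent forms C12–C13 and installs the 2-substituted butadiene; the axial neopentyl ester should be spared at 0 °C.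

Step 11
Reactants: 16 triene ester
Product: 17 7α,8α-epoxide
Conditions: mCPBA (1.05 equiv), NaHCO3, CH2Cl2, −20 to 0 °C
Reagents that add atoms: 3-chloroperbenzoic acid OOC(=O)c1cccc(Cl)c1
Why: Prilezhaev epoxidation should pick the electron-rich trisubstituted C7=C8 alkene over the conjugated diene and attack the α-face opposite the axial C10 methyl, which sets C8 (oxygen α, methyl β).

Step 12
Reactants: 17 7α,8α-epoxide
Product: 18 8α,19-diol
Conditions: LiAlH4, THF, 0 °C to reflux
Reagents that add atoms: none
Why: Hydride reduction of the ester to the C19 alcohol and SN2 opening of the epoxide at the less substituted C7 (β-attack at C8 is blocked by substitution and the 1,3-diaxial C10 methyl), so the C8–O bond and its α configuration are kept.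

Step 13
Reactants: 18 8α,19-diol; 19 (E)-4-methoxycinnamoyl chloride
Product: 20 target ester
Conditions: Et3N, DMAP (cat.), CH2Cl2, 0 °C to rt
Reagents that add atoms: none
Why: DMAP-catalysed acylation should take only the primary C19 alcohol, the tertiary 8-OH being inert under these conditions, and the E alkene comes unchanged from 19.

Compound list
1 | (R)-(−)-carvone, (5R)-2-methyl-5-(prop-1-en-2-yl)cyclohex-2-en-1-one | CC1=CC[C@H](CC1=O)C(C)=C | starting material
2 | 6-methylcarvone, (5R)-2,6-dimethyl-5-(prop-1-en-2-yl)cyclohex-2-en-1-one, both C6 epimers | CC1=CC[C@H](C(C)C1=O)C(C)=C | intermediate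
3 | 2-bromoethyl trifluoromethanesulfonate | BrCCOS(=O)(=O)C(F)(F)F | starting material
4 | (5S,6S)-6-(2-bromoethyl)-2,6-dimethyl-5-(prop-1-en-2-yl)cyclohex-2-en-1-one; 6-methyl cis and 6-bromoethyl trans to the isopropenyl group | O=C1[C@@](C)(CCBr)[C@H](C(C)=C)CC=C1C | intermediate
5 | allylic alcohol: 4 with the isopropenyl methyl oxidised, 6-(2-bromoethyl)-5-(3-hydroxyprop-1-en-2-yl)-2,6-dimethylcyclohex-2-en-1-one, ring stereocentres as in 4 | O=C1[C@@](C)(CCBr)[C@H](C(=C)CO)CC=C1C | intermediate
6 | enal: 2-[2-(2-bromoethyl)-2,4-dimethyl-3-oxocyclohex-4-en-1-yl]prop-2-enal, ring stereocentres as in 4 | O=C1[C@@](C)(CCBr)[C@H](C(=C)C=O)CC=C1C | intermediate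
7 | methyl 2-[2-(2-bromoethyl)-2,4-dimethyl-3-oxocyclohex-4-en-1-yl]prop-2-enoate, ring stereocentres as in 4 | O=C1[C@@](C)(CCBr)[C@H](C(=C)C(=O)OC)CC=C1C | intermediate
8 | methyl 9-oxo-11,12,13,14,15,16,18-heptanorlabd-7-en-19-oate; trans-decalin with 5α-H, 10β-CH3, 8-CH3, 4-CO2CH3 (both C4 epimers) | O=C1[C@@]2(C)CCCC(C(=O)OC)[C@@H]2CC=C1C | intermediate
9 | methyl 12,13,14,15,16,18-hexanorlabda-7,9(11)-dien-19-oate; 5α-H, 10β-CH3, both C4 epimers | C=C1[C@@]2(C)CCCC(C(=O)OC)[C@@H]2CC=C1C | intermediate
10 | methyl 12,13,14,15,16-pentanorlabda-7,9(11)-dien-19-oate; 4α-CH3, 4β-CO2CH3, 5α-H, 10β-CH3 | C=C1[C@@]2(C)CCC[C@](C)(C(=O)OC)[C@@H]2CC=C1C | intermediate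
11 | B-alkyl-9-BBN adduct: 10 carrying 9-borabicyclo[3.3.1]nonan-9-yl on C11 and H-9α | C(B1C2CCCC1CCC2)[C@@H]1[C@@]2(C)CCC[C@](C)(C(=O)OC)[C@@H]2CC=C1C | intermediate
12 | methyl 12-hydroxy-13,14,15,16-tetranorlabd-7-en-19-oate (H-9α) | OCC[C@@H]1[C@@]2(C)CCC[C@](C)(C(=O)OC)[C@@H]2CC=C1C | intermediate
13 | methyl 12-iodo-13,14,15,16-tetranorlabd-7-en-19-oate | ICC[C@@H]1[C@@]2(C)CCC[C@](C)(C(=O)OC)[C@@H]2CC=C1C | intermediate
14 | chloroprene, 2-chlorobuta-1,3-diene | C=CC(Cl)=C | starting material
15 | buta-1,3-dien-2-ylmagnesium chloride | C=CC(=C)[Mg]Cl | intermediate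
16 | methyl labda-7,13(16),14-trien-19-oate | C=CC(=C)CC[C@@H]1[C@@]2(C)CCC[C@](C)(C(=O)OC)[C@@H]2CC=C1C | intermediate
17 | methyl 7α,8α-epoxylabda-13(16),14-dien-19-oate | C=CC(=C)CC[C@@H]1[C@@]2(C)CCC[C@](C)(C(=O)OC)[C@@H]2C[C@@H]3[C@@]1(C)O3 | intermediate
18 | labda-13(16),14-diene-8α,19-diol | C=CC(=C)CC[C@@H]1[C@@]2(C)CCC[C@](C)(CO)[C@@H]2CC[C@@]1(C)O | intermediate
19 | (E)-4-methoxycinnamoyl chloride, (2E)-3-(4-methoxyphenyl)prop-2-enoyl chloride | COc1ccc(/C=C/C(=O)Cl)cc1 | starting material
20 | 8α-hydroxylabda-13(16),14-dien-19-yl (E)-4-methoxycinnamate, CNP0249194.1 | C=CC(=C)CC[C@@H]1[C@@]2(C)CCC[C@](C)(COC(=O)/C=C/c3ccc(OC)cc3)[C@@H]2CC[C@@]1(C)O | target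

Total step count: 13. Longest linear sequence: 13 steps (1 to 20).

Steps most likely to fail

Step 8. Carbon monoxide uptake by the hindered B-alkyl-9-BBN may stall, so that work-up returns mainly the unhomologated alcohol, and the hydroboration may lose some α-face selectivity at C9. The fallback sets out from 10 and builds C12 by olefination instead. Hydroboration of 10 (9-BBN; then NaOH, H2O2) gives methyl 11-hydroxy-12,13,14,15,16-pentanorlabd-7-en-19-oate F1. Buffered Dess–Martin oxidation gives the aldehyde methyl 11-oxo-12,13,14,15,16-pentanorlabd-7-en-19-oate F2. Wittig methylenation (Ph3P=CH2, THF, 0 °C) gives the C9-vinyl compound methyl 13,14,15,16-tetranorlabda-7,11-dien-19-oate F3. 9-BBN then adds to the monosubstituted alkene only, giving the C12 borane F4, and a B-alkyl Suzuki–Miyaura coupling of this borane and chloroprene 14 (Pd(OAc)2, SPhos, K3PO4, THF/H2O) forms C12–C13. The route is rejoined at 16.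

Step 2. The hindered tetrasubstituted enolate may give O-alkylation or base-induced elimination of the triflate instead of C-alkylation. The fallback sets out from 2 and brings in C1–C2 as an allyl group. Alkylation of 2 (LiN(iPr)2; allyl bromide) gives the 6-allyl-6-methyl ketone F7, the allyl group entering anti to isopropenyl as before. SeO2/t-BuOOH oxidation gives the allylic alcohol F8, and the MnO2/triazolium/MeOH oxidation converts it through the enal F9 into the allyl acrylate ester F10. Ozonolysis of the only electron-rich alkene (O3, CH2Cl2/MeOH, −78 °C; then NaBH4) gives the 2-hydroxyethyl acrylate ester F11, and CBr4/PPh3 converts it into the bromide. The route is rejoined at 7.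

Step 5. Hydrogen transfer to the C2 radical before ring closure, or attack of that radical on the enone β-carbon C7, may divert material from the 6-endo closure. The fallback sets out from 7 and closes the same bond by a polar Michael addition. Kornblum substitution (NaNO2, phloroglucinol, DMF) gives the nitroalkane F5, whose C2–H is far more acidic than any other proton in the molecule. Catalytic DBU in MeCN then effects an intramolecular 6-endo nitronate Michael addition to C3 of the acrylate, giving the 2-nitro decalin keto ester F6. Radical denitration (Bu3SnH, AIBN, toluene, reflux) removes the nitro group, and the route is rejoined at 8.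

Further compounds
F1 | step 8 | methyl 11-hydroxy-12,13,14,15,16-pentanorlabd-7-en-19-oate | OC[C@@H]1[C@@]2(C)CCC[C@](C)(C(=O)OC)[C@@H]2CC=C1C
F2 | step 8 | methyl 11-oxo-12,13,14,15,16-pentanorlabd-7-en-19-oate | O=C[C@@H]1[C@@]2(C)CCC[C@](C)(C(=O)OC)[C@@H]2CC=C1C
F3 | step 8 | methyl 13,14,15,16-tetranorlabda-7,11-dien-19-oate | C=C[C@@H]1[C@@]2(C)CCC[C@](C)(C(=O)OC)[C@@H]2CC=C1C
F4 | step 8 | B-alkyl-9-BBN adduct of F3 carrying boron on C12 | C(C[C@@H]1[C@@]2(C)CCC[C@](C)(C(=O)OC)[C@@H]2CC=C1C)B1C2CCCC1CCC2
F5 | step 5 | methyl 2-[2,4-dimethyl-2-(2-nitroethyl)-3-oxocyclohex-4-en-1-yl]prop-2-enoate, ring stereocentres as in 7 | O=C1[C@@](C)(CC[N+](=O)[O-])[C@H](C(=C)C(=O)OC)CC=C1C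
F6 | step 5 | methyl 2-nitro-9-oxo-11,12,13,14,15,16,18-heptanorlabd-7-en-19-oate, C2 and C4 epimers | O=C1[C@@]2(C)CC([N+](=O)[O-])CC(C(=O)OC)[C@@H]2CC=C1C
F7 | step 2 | 6-allyl-2,6-dimethyl-5-(prop-1-en-2-yl)cyclohex-2-en-1-one, allyl trans to isopropenyl | O=C1[C@@](C)(CC=C)[C@H](C(C)=C)CC=C1C
F8 | step 2 | 6-allyl-5-(3-hydroxyprop-1-en-2-yl)-2,6-dimethylcyclohex-2-en-1-one, stereocentres as in F7 | O=C1[C@@](C)(CC=C)[C@H](C(=C)CO)CC=C1C
F9 | step 2 | 2-(2-allyl-2,4-dimethyl-3-oxocyclohex-4-en-1-yl)prop-2-enal, stereocentres as in F7 | O=C1[C@@](C)(CC=C)[C@H](C(=C)C=O)CC=C1C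
F10 | step 2 | methyl 2-(2-allyl-2,4-dimethyl-3-oxocyclohex-4-en-1-yl)prop-2-enoate, stereocentres as in F7 | O=C1[C@@](C)(CC=C)[C@H](C(=C)C(=O)OC)CC=C1C
F11 | step 2 | methyl 2-[2-(2-hydroxyethyl)-2,4-dimethyl-3-oxocyclohex-4-en-1-yl]prop-2-enoate, stereocentres as in F7 | O=C1[C@@](C)(CCO)[C@H](C(=C)C(=O)OC)CC=C1C
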